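**Retrosynthetic overview**

1. Labels: C7 and C8 are the aryl-bearing and hydroxymethyl-bearing dioxane carbons, C9 the hydroxymethyl carbon, O7 and O8 their ring oxygens; ring A is the pendant catechol ring; ring B is the fused arene (enal on B1, OMe on B3, O8 on B4, O7 on B5). The target is traced back, through acid deprotection, Wittig two-carbon homologation, ester-to-aldehyde adjustment and O-methylation at B3, to a ring-B phenol ester.
2. The ring-B phenol is traced back by dehydrogenation to a dioxene-fused cyclohexenone, in which ring B is still a carbocycle at the cyclohexane-1,3-dione oxidation level.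
3. Key disconnection: the B4–O8 and O7–C7 bonds of the dioxene. This gives a (2R,3R)-trans aryl epoxide (from 5-hydroxyvanillin by olefination and asymmetric epoxidation) and the metal carbene of methyl 4-diazo-3,5-dioxocyclohexane-1-carboxylate.
4. Feature on which the plan rests: B3, B4 and B5 are three contiguous oxygen-bearing carbons and B1 is para to B4. This is the pattern of a 5-substituted cyclohexane-1,3-dione whose C2 (= B4) is unique by symmetry. C7 is benzylic to the trioxygenated ring A, so it is the epoxide carbon that ionises.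
5. Ring order: ring A is bought; the oxirane is built on its side chain; the 1,4-dioxene ring closes in the key step onto a preformed six-membered carbocycle; that carbocycle is aromatised to ring B last.

Key step: step 7

Remark on the chemistry: ring carbon B1 of compounds 12 to 15 forms without control (two epimers, carried together) and becomes sp2 in step 8. Intermediates 10 and 11 are drawn metal-free for clarity, although they may stay associated with ruthenium in the flask.

**Route**

Step 1
Reactants: 1 5-hydroxyvanillin (3,4-dihydroxy-5-methoxybenzaldehyde)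
Product: 2 3-methoxy-4,5-bis(methoxymethoxy)benzaldehyde
Conditions: MOMCl (3 equiv), iPr2NEt, CH2Cl2, 0 °C to rt
Reagents that add atoms: chloromethyl methyl ether, COCCl
Why: O-alkylation of both phenols by the reactive α-chloro ether (MOM protection) masks the catechol as acetals that are stable to base, hydride, enolate and carbene chemistry and are removed only by the final acid treatment.

Step 2
Reactants: 2 3-methoxy-4,5-bis(methoxymethoxy)benzaldehyde; 3 triethyl phosphonoacetate
Product: 4 ethyl (E)-3-[3-methoxy-4,5-bis(methoxymethoxy)phenyl]prop-2-enoate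
Conditions: NaH, THF, 0 °C to rt
Reagents that add atoms: none
Why: Horner–Wadsworth–Emmons olefination of an aryl aldehyde with a stabilised phosphonate anion should give the E-enoate under thermodynamic control of the elimination.

Step 3
Reactants: 4 ethyl (E)-3-[3-methoxy-4,5-bis(methoxymethoxy)phenyl]prop-2-enoate
Product: 5 (E)-3-[3-methoxy-4,5-bis(methoxymethoxy)phenyl]prop-2-en-1-ol
Conditions: iBu2AlH (2.5 equiv), CH2Cl2, −78 °C; aqueous potassium sodium tartrate work-up
Reagents that add atoms: none
Why: 1,2-Reduction of the enoate by iBu2AlH at low temperature should give the E-allylic alcohol without touching the alkene or the acetals.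

Step 4
Reactants: 5 (E)-3-[3-methoxy-4,5-bis(methoxymethoxy)phenyl]prop-2-en-1-ol
Product: 6 [(2R,3R)-3-[3-methoxy-4,5-bis(methoxymethoxy)phenyl]oxiran-2-yl]methanol
Conditions: Ti(OiPr)4 (10 mol%), D-(−)-diisopropyl tartrate (12 mol%), tBuOOH (2 equiv, in decane), 4 Å molecular sieves, CH2Cl2, −25 °C; cold aqueous NaOH/brine work-up
Reagents that add atoms: tert-butyl hydroperoxide, CC(C)(C)OO
Why: Sharpless asymmetric epoxidation with the D-(−)-tartrate ligand delivers oxygen to the face of the E-allylic alcohol that gives the (2R,3R)-epoxide, setting C7 and C8 together, while catalytic titanium, sieves and a basic work-up spare the acid-sensitive benzylic epoxide.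

Step 5
Reactants: 6 [(2R,3R)-3-[3-methoxy-4,5-bis(methoxymethoxy)phenyl]oxiran-2-yl]methanol
Product: 7 tert-butyl{[(2R,3R)-3-[3-methoxy-4,5-bis(methoxymethoxy)phenyl]oxiran-2-yl]methoxy}dimethylsilane
Conditions: TBSCl, imidazole, CH2Cl2, 0 °C to rt
Reagents that add atoms: tert-butyldimethylsilyl chloride, CC(C)(C)[Si](C)(C)Cl
Why: Imidazole-mediated silylation of the primary alcohol, done at once on crude 6 under non-acidic conditions, removes the O–H bond that would otherwise intercept the carbene in step 7.

Step 6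
Reactants: 8 methyl 3,5-dioxocyclohexane-1-carboxylate
Product: 9 methyl 4-diazo-3,5-dioxocyclohexane-1-carboxylate
Conditions: 4-acetamidobenzenesulfonyl azide, Et3N, MeCN, 0 °C to rt
Reagents that add atoms: 4-acetamidobenzenesulfonyl azide, CC(=O)Nc1ccc(cc1)S(=O)(=O)N=[N+]=[N-]
Why: Regitz diazo transfer takes place at the doubly activated methylene between the two carbonyls, the only position acidic enough for Et3N, and should give the stable 2-diazo-1,3-dione.

Step 7
Reactants: 7 tert-butyl{[(2R,3R)-3-[3-methoxy-4,5-bis(methoxymethoxy)phenyl]oxiran-2-yl]methoxy}dimethylsilane; 9 methyl 4-diazo-3,5-dioxocyclohexane-1-carboxylate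
Product: 12 methyl (2R,3R)-3-{[tert-butyl(dimethyl)silyl]oxymethyl}-2-[3-methoxy-4,5-bis(methoxymethoxy)phenyl]-5-oxo-2,3,5,6,7,8-hexahydro-1,4-benzodioxine-7-carboxylate (both epimers at ring carbon B1), via oxonium ylide 10 (not isolated), via benzylic zwitterion 11 (not isolated)
Conditions: [CpRu(CH3CN)3]PF6 (5 mol%), 1,10-phenanthroline (5 mol%), 9 (2 equiv) added over 6 h, CH2Cl2, 60 °C (sealed vessel)
Reagents that add atoms: none
Why: Proposed new method: the catalyst expels N2 from 9 to give an electrophilic ruthenium carbene at B4, the epoxide oxygen of 7 adds to it (B4–O8 bond) to give oxonium ylide 10, the strained benzylic C7–O bond then ionises to the contact ion pair 11, and the neighbouring enolate oxygen re-bonds to C7 (O7–C7 bond) on the side the epoxide oxygen has just vacated. The closest known reaction type is the [CpRu(CH3CN)3]PF6/phenanthroline-catalysed insertion of acyclic α-diazo-β-ketoester carbenes into terminal and styrene-type epoxides, which gives 1,4-dioxenes with retention at the ionising carbon; a cyclic 2-diazo-1,3-dione and a trans-2,3-disubstituted, electron-rich aryl epoxide are substrate classes not yet shown. The one ring closed is the six-membered dioxene, in a formal (3+3) mode: the enolate oxygen captures the C7 cation along the O7–B5=B4–O8–C8–C7 chain, and the cyclic dione holds O7 and O8 cis on the B4=B5 bond. C8 is never broken and keeps its R configuration; C7 is re-formed R by front-side collapse of the ion pair, and if the pair loosens the fixed C8 centre should still steer closure to the trans-diequatorial ring, so a leak would cost diastereomeric but not enantiomeric purity. The step needs C7–O rather than C8–O cleavage (benzylic stabilisation by ring A against the inductively deactivated C8), oxygen rather than carbon capture by the enolate (six-membered dioxene against a strained oxetane) and a single constitution (the two dione carbonyls are equivalent); slow addition of 9 limits carbene dimerisation and the phenanthroline ligand tempers Lewis acidity toward the epoxide.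

Step 8
Reactants: 12 methyl (2R,3R)-3-{[tert-butyl(dimethyl)silyl]oxymethyl}-2-[3-methoxy-4,5-bis(methoxymethoxy)phenyl]-5-oxo-2,3,5,6,7,8-hexahydro-1,4-benzodioxine-7-carboxylate
Product: 16 methyl (2R,3R)-3-{[tert-butyl(dimethyl)silyl]oxymethyl}-5-hydroxy-2-[3-methoxy-4,5-bis(methoxymethoxy)phenyl]-2,3-dihydro-1,4-benzodioxine-7-carboxylate, via lithium enolate 13 (not isolated), via phenylselanyl ketone 14 (not isolated), via cyclohexadienone 15 (not isolated)
Conditions: LiN(iPr)2 (1.2 equiv), THF, −78 °C; PhSeBr (1.3 equiv), −78 °C; then 30% aqueous H2O2, pyridine, CH2Cl2, 0 °C to rt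
Reagents that add atoms: none
Why: α-Selenenylation of the kinetic lithium enolate followed by selenoxide syn-elimination (Reich–Sharpless dehydrogenation) should place the B1=B2 double bond in the vinylogous ester to give dienone 15, the keto tautomer of the phenol, which aromatises at once, so both B1 epimers (and any selenide formed at B1 through the ester enolate) converge on one arene with C7 and C8 untouched.

Step 9
Reactants: 16 methyl (2R,3R)-3-{[tert-butyl(dimethyl)silyl]oxymethyl}-5-hydroxy-2-[3-methoxy-4,5-bis(methoxymethoxy)phenyl]-2,3-dihydro-1,4-benzodioxine-7-carboxylate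
Product: 17 methyl (2R,3R)-3-{[tert-butyl(dimethyl)silyl]oxymethyl}-5-methoxy-2-[3-methoxy-4,5-bis(methoxymethoxy)phenyl]-2,3-dihydro-1,4-benzodioxine-7-carboxylate
Conditions: MeI, K2CO3, acetone, 50 °C
Reagents that add atoms: iodomethane, CI
Why: Williamson etherification of the only free phenol (B3–OH) under mild carbonate conditions installs the ring-B methoxy group and leaves the ester, silyl ether and acetals alone.

Step 10
Reactants: 17 methyl (2R,3R)-3-{[tert-butyl(dimethyl)silyl]oxymethyl}-5-methoxy-2-[3-methoxy-4,5-bis(methoxymethoxy)phenyl]-2,3-dihydro-1,4-benzodioxine-7-carboxylate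
Product: 18 [(2R,3R)-3-{[tert-butyl(dimethyl)silyl]oxymethyl}-5-methoxy-2-[3-methoxy-4,5-bis(methoxymethoxy)phenyl]-2,3-dihydro-1,4-benzodioxin-7-yl]methanol
Conditions: iBu2AlH (2.5 equiv), CH2Cl2, −78 to 0 °C; aqueous potassium sodium tartrate work-up
Reagents that add atoms: none
Why: Hydride reduction of the aryl ester by iBu2AlH should give the benzylic alcohol cleanly, since no other reducible group is present.

Step 11
Reactants: 18 [(2R,3R)-3-{[tert-butyl(dimethyl)silyl]oxymethyl}-5-methoxy-2-[3-methoxy-4,5-bis(methoxymethoxy)phenyl]-2,3-dihydro-1,4-benzodioxin-7-yl]methanol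
Product: 19 (2R,3R)-3-{[tert-butyl(dimethyl)silyl]oxymethyl}-5-methoxy-2-[3-methoxy-4,5-bis(methoxymethoxy)phenyl]-2,3-dihydro-1,4-benzodioxine-7-carbaldehyde
Conditions: MnO2 (excess), CH2Cl2, rt
Reagents that add atoms: none
Why: MnO2 oxidation is selective for the benzylic alcohol and stops at the aldehyde under neutral conditions that the acetals and silyl ether tolerate.

Step 12
Reactants: 19 (2R,3R)-3-{[tert-butyl(dimethyl)silyl]oxymethyl}-5-methoxy-2-[3-methoxy-4,5-bis(methoxymethoxy)phenyl]-2,3-dihydro-1,4-benzodioxine-7-carbaldehyde; 20 (formylmethylene)triphenylphosphorane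
Product: 21 (E)-3-[(2R,3R)-3-{[tert-butyl(dimethyl)silyl]oxymethyl}-5-methoxy-2-[3-methoxy-4,5-bis(methoxymethoxy)phenyl]-2,3-dihydro-1,4-benzodioxin-7-yl]prop-2-enal
Conditions: 20 (1.3 equiv), toluene, 80 °C
Reagents that add atoms: none
Why: Wittig olefination with the stabilised formyl ylide should give the E-enal, and a small excess of ylide at moderate temperature holds back a second homologation of the less electrophilic product.

Step 13
Reactants: 21 (E)-3-[(2R,3R)-3-{[tert-butyl(dimethyl)silyl]oxymethyl}-5-methoxy-2-[3-methoxy-4,5-bis(methoxymethoxy)phenyl]-2,3-dihydro-1,4-benzodioxin-7-yl]prop-2-enal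
Product: 22 (E)-3-[(2R,3R)-2-(3,4-dihydroxy-5-methoxyphenyl)-3-(hydroxymethyl)-5-methoxy-2,3-dihydro-1,4-benzodioxin-7-yl]prop-2-enal (CNP0103768.1)
Conditions: 2 M aqueous HCl, THF, 40 °C, under argon
Reagents that add atoms: none
Why: Acid-catalysed hydrolysis of the two aryl MOM acetals and of the primary silyl ether (global deprotection) leaves the aryl–alkyl ether bonds and the enal intact, and a reversible opening at benzylic C7 could only re-close to the same trans ring because C8 is fixed.

**Compound list**

1 | 5-hydroxyvanillin (3,4-dihydroxy-5-methoxybenzaldehyde) | COc1cc(C=O)cc(O)c1O | starting material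
2 | 3-methoxy-4,5-bis(methoxymethoxy)benzaldehyde | COc1cc(C=O)cc(OCOC)c1OCOC | intermediate
3 | triethyl phosphonoacetate | CCOC(=O)CP(=O)(OCC)OCC | starting material
4 | ethyl (E)-3-[3-methoxy-4,5-bis(methoxymethoxy)phenyl]prop-2-enoate | COc1cc(/C=C/C(=O)OCC)cc(OCOC)c1OCOC | intermediate
5 | (E)-3-[3-methoxy-4,5-bis(methoxymethoxy)phenyl]prop-2-en-1-ol | COc1cc(/C=C/CO)cc(OCOC)c1OCOC | intermediate
6 | [(2R,3R)-3-[3-methoxy-4,5-bis(methoxymethoxy)phenyl]oxiran-2-yl]methanol | COc1cc([C@H]2O[C@@H]2CO)cc(OCOC)c1OCOC | intermediate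
7 | tert-butyl{[(2R,3R)-3-[3-methoxy-4,5-bis(methoxymethoxy)phenyl]oxiran-2-yl]methoxy}dimethylsilane | COc1cc([C@H]2O[C@@H]2CO[Si](C)(C)C(C)(C)C)cc(OCOC)c1OCOC | intermediate
8 | methyl 3,5-dioxocyclohexane-1-carboxylate | COC(=O)C1CC(=O)CC(=O)C1 | starting material
9 | methyl 4-diazo-3,5-dioxocyclohexane-1-carboxylate | COC(=O)C1CC(=O)C(=[N+]=[N-])C(=O)C1 | intermediate
10 | oxonium ylide from epoxide 7 and the carbene of 9 (step 7, not isolated) | COc1cc([C@H]2[O+](C3=C([O-])CC(C(=O)OC)CC3=O)[C@@H]2CO[Si](C)(C)C(C)(C)C)cc(OCOC)c1OCOC | intermediate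
11 | ring-opened benzylic cation/enolate zwitterion (step 7, not isolated) | COc1cc([CH+][C@@H](CO[Si](C)(C)C(C)(C)C)OC2=C([O-])CC(C(=O)OC)CC2=O)cc(OCOC)c1OCOC | intermediate
12 | methyl (2R,3R)-3-{[tert-butyl(dimethyl)silyl]oxymethyl}-2-[3-methoxy-4,5-bis(methoxymethoxy)phenyl]-5-oxo-2,3,5,6,7,8-hexahydro-1,4-benzodioxine-7-carboxylate (B1 epimers) | COc1cc([C@H]2OC3=C(O[C@@H]2CO[Si](C)(C)C(C)(C)C)C(=O)CC(C(=O)OC)C3)cc(OCOC)c1OCOC | intermediate
13 | lithium enolate of 12 across B3–B2 (step 8, not isolated) | COc1cc([C@H]2OC3=C(O[C@@H]2CO[Si](C)(C)C(C)(C)C)C(O[Li])=CC(C(=O)OC)C3)cc(OCOC)c1OCOC | intermediate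
14 | B2-phenylselanyl ketone (step 8, not isolated) | COc1cc([C@H]2OC3=C(O[C@@H]2CO[Si](C)(C)C(C)(C)C)C(=O)C([Se]c4ccccc4)C(C(=O)OC)C3)cc(OCOC)c1OCOC | intermediate
15 | cross-conjugated cyclohexadienone, keto tautomer of 16 (step 8, not isolated) | COc1cc([C@H]2OC3=C(O[C@@H]2CO[Si](C)(C)C(C)(C)C)C(=O)C=C(C(=O)OC)C3)cc(OCOC)c1OCOC | intermediate
16 | methyl (2R,3R)-3-{[tert-butyl(dimethyl)silyl]oxymethyl}-5-hydroxy-2-[3-methoxy-4,5-bis(methoxymethoxy)phenyl]-2,3-dihydro-1,4-benzodioxine-7-carboxylate | COc1cc([C@H]2Oc3cc(C(=O)OC)cc(O)c3O[C@@H]2CO[Si](C)(C)C(C)(C)C)cc(OCOC)c1OCOC | intermediate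
17 | methyl (2R,3R)-3-{[tert-butyl(dimethyl)silyl]oxymethyl}-5-methoxy-2-[3-methoxy-4,5-bis(methoxymethoxy)phenyl]-2,3-dihydro-1,4-benzodioxine-7-carboxylate | COc1cc([C@H]2Oc3cc(C(=O)OC)cc(OC)c3O[C@@H]2CO[Si](C)(C)C(C)(C)C)cc(OCOC)c1OCOC | intermediate
18 | [(2R,3R)-3-{[tert-butyl(dimethyl)silyl]oxymethyl}-5-methoxy-2-[3-methoxy-4,5-bis(methoxymethoxy)phenyl]-2,3-dihydro-1,4-benzodioxin-7-yl]methanol | COc1cc([C@H]2Oc3cc(CO)cc(OC)c3O[C@@H]2CO[Si](C)(C)C(C)(C)C)cc(OCOC)c1OCOC | intermediate
19 | (2R,3R)-3-{[tert-butyl(dimethyl)silyl]oxymethyl}-5-methoxy-2-[3-methoxy-4,5-bis(methoxymethoxy)phenyl]-2,3-dihydro-1,4-benzodioxine-7-carbaldehyde | COc1cc([C@H]2Oc3cc(C=O)cc(OC)c3O[C@@H]2CO[Si](C)(C)C(C)(C)C)cc(OCOC)c1OCOC | intermediate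
20 | (formylmethylene)triphenylphosphorane | O=CC=P(c1ccccc1)(c1ccccc1)c1ccccc1 | starting material
21 | (E)-3-[(2R,3R)-3-{[tert-butyl(dimethyl)silyl]oxymethyl}-5-methoxy-2-[3-methoxy-4,5-bis(methoxymethoxy)phenyl]-2,3-dihydro-1,4-benzodioxin-7-yl]prop-2-enal | COc1cc([C@H]2Oc3cc(/C=C/C=O)cc(OC)c3O[C@@H]2CO[Si](C)(C)C(C)(C)C)cc(OCOC)c1OCOC | intermediate
22 | (E)-3-[(2R,3R)-2-(3,4-dihydroxy-5-methoxyphenyl)-3-(hydroxymethyl)-5-methoxy-2,3-dihydro-1,4-benzodioxin-7-yl]prop-2-enal | COc1cc([C@H]2Oc3cc(/C=C/C=O)cc(OC)c3O[C@@H]2CO)cc(O)c1O | target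

**Step count**

Total step count: 13.
Longest linear sequence: 12 steps (steps 1 to 5 and 7 to 13, from 1 to 22); step 6 is a one-step branch.

**Steps most likely to fail**

1. Step 7 (carbene–epoxide (3+3) closure). What may go wrong:
- the carbene may be lost to dimerisation, to deoxygenation of the epoxide, or to electrophilic attack on ring A;
- the activated epoxide may rearrange by hydride shift before the enolate oxygen reaches C7;
- a loose ion pair would erode the trans selectivity.

Fallback (known chemistry, from 5, returning at 17):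
- Sharpless epoxidation of 5 with L-(+)-diisopropyl tartrate should give the enantiomeric [(2S,3S)-3-[3-methoxy-4,5-bis(methoxymethoxy)phenyl]oxiran-2-yl]methanol F1. Silylation (TBSCl, imidazole) gives the (2S,3S)-epoxy silyl ether F2.
- Separately, commercial methyl 3,4-dihydroxy-5-methoxybenzoate (COC(=O)c1cc(O)c(O)c(OC)c1) is allylated at its more acidic 4-hydroxyl (allyl bromide, KHCO3, DMF) to give methyl 4-(allyloxy)-3-hydroxy-5-methoxybenzoate F3.
- The phenoxide of F3 (catalytic Cs2CO3, DMF, 80 °C) should open F2 at the benzylic carbon by SN2 with inversion. This forms the O7–C7 bond and gives the (1R,2S)-aryl ether alcohol F4.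
- Zerovalent palladium (Pd(PPh3)4, morpholine, THF) removes the allyl group to give the phenol F5.
- Intramolecular Mitsunobu etherification (PPh3, diisopropyl azodicarboxylate, THF) closes O8–C8 with inversion and should give 17, from which steps 10 to 13 follow unchanged.

2. Step 8 (dehydrogenative aromatisation). What may go wrong:
- enolisation may be unselective and selenenylation may occur more than once;
- the selenoxide may lack a syn hydrogen;
- the peroxide may attack the electron-rich enol ether;
- traces of acid may ionise the C7–O7 vinylogous ester bond of 12 before the ring is aromatic.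

Fallback (from 12, returning at 16): LiN(iPr)2 then Me3SiCl (THF, −78 °C) should give the trimethylsilyl dienol ether F6. Saegusa–Ito oxidation with Pd(OAc)2 in MeCN at rt (divalent palladium enolate, β-hydride elimination) gives the dienone, which tautomerises to 16. No peroxide or selenium is involved.

3. Step 4 (asymmetric epoxidation). What may go wrong: the Lewis-acidic titanium alkoxide may open the electron-rich benzylic epoxide with isopropanol or tartrate, during the reaction or on work-up.

Fallback (from 5, returning at 7): silylation of 5 (TBSCl, imidazole) gives the (E)-allylic silyl ether F7. Shi epoxidation follows, using the D-fructose-derived ketone (1,2:4,5-di-O-isopropylidene-β-D-erythro-2,3-hexodiulo-2,6-pyranose, 30 mol%), Oxone (2KHSO5·KHSO4·K2SO4), K2CO3 and Bu4NHSO4 in MeCN/dimethoxymethane/aqueous buffer at pH 10.5 and 0 °C. This dioxirane oxidation runs under basic buffer and should give the (2R,3R)-epoxide 7 directly.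

**Further compounds**

F1 | step 7 | [(2S,3S)-3-[3-methoxy-4,5-bis(methoxymethoxy)phenyl]oxiran-2-yl]methanol | COc1cc([C@@H]2O[C@H]2CO)cc(OCOC)c1OCOC
F2 | step 7 | tert-butyl{[(2S,3S)-3-[3-methoxy-4,5-bis(methoxymethoxy)phenyl]oxiran-2-yl]methoxy}dimethylsilane | COc1cc([C@@H]2O[C@H]2CO[Si](C)(C)C(C)(C)C)cc(OCOC)c1OCOC
F3 | step 7 | methyl 4-(allyloxy)-3-hydroxy-5-methoxybenzoate | COC(=O)c1cc(O)c(OCC=C)c(OC)c1
F4 | step 7 | methyl 4-(allyloxy)-3-{(1R,2S)-3-[tert-butyl(dimethyl)silyl]oxy-2-hydroxy-1-[3-methoxy-4,5-bis(methoxymethoxy)phenyl]propoxy}-5-methoxybenzoate | COC(=O)c1cc(O[C@H](c2cc(OC)c(OCOC)c(OCOC)c2)[C@@H](O)CO[Si](C)(C)C(C)(C)C)c(OCC=C)c(OC)c1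
F5 | step 7 | methyl 3-{(1R,2S)-3-[tert-butyl(dimethyl)silyl]oxy-2-hydroxy-1-[3-methoxy-4,5-bis(methoxymethoxy)phenyl]propoxy}-4-hydroxy-5-methoxybenzoate | COC(=O)c1cc(O[C@H](c2cc(OC)c(OCOC)c(OCOC)c2)[C@@H](O)CO[Si](C)(C)C(C)(C)C)c(O)c(OC)c1
F6 | step 8 | trimethylsilyl dienol ether of 12 (silyloxy on B3, double bonds B3=B2 and B4=B5) | COc1cc([C@H]2OC3=C(O[C@@H]2CO[Si](C)(C)C(C)(C)C)C(O[Si](C)(C)C)=CC(C(=O)OC)C3)cc(OCOC)c1OCOC
F7 | step 4 | tert-butyl{[(E)-3-[3-methoxy-4,5-bis(methoxymethoxy)phenyl]prop-2-en-1-yl]oxy}dimethylsilane | COc1cc(/C=C/CO[Si](C)(C)C(C)(C)C)cc(OCOC)c1OCOC
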